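## Analysis of the target

The target 33 is a C50 carotenoid of the ε,ε type. Two 1,1,5-trimethylcyclohex-4-ene rings (ring A and ring B) are joined through C6 and C6′ by an all-E chain of nine conjugated double bonds (C7 to C7′) with methyl groups at C9, C13, C13′ and C9′. Each ring carries a five-carbon arm on C2: 3-methylbut-2-enyl on ring A and (E)-4-hydroxy-3-methylbut-2-enyl on ring B. The four stereocentres are the methines C2/C6 and C2′/C6′ that flank the quaternary C1 and C1′. In ring A the arm and the chain are cis, in ring B trans. A CIP analysis of the structure gives (2S,6R,2′R,6′S): C2 and C2′ have the same spatial sense (the letter changes only because the hydroxyl raises the priority of the arm), while C6 and C6′ are opposite. The molecule is therefore unsymmetrical in the arms and in the relative configuration of the rings, and the cis ring A is the less stable arrangement. Sensitive features are the polyene (light, oxygen, acid), the doubly allylic C6–H and C6′–H (through which C4=C5 can slip into conjugation under acid or base) and the primary allylic alcohol. The route rests on one feature of ring A: C1″ (the CH2 of the arm), C2, C1, C6 and C7 form a cyclopentene once C1″ and C7 are joined, and C3–C4=C5 bridges it, so ring A is a bicyclo[3.2.1]octa-2,6-diene with its two-carbon bridge cut.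

## Retrosynthetic reasoning

**33 from 32.** Only the oxidation level of the arm changes. The hydroxyl is carried as the methyl ester because the ester arm arises E-selectively by olefination and survives the acidic phosphonium salt formation, where a free allylic alcohol could ionise. The forward step is a hydride reduction of one ester on the finished polyene.

**32 from 30 and 27; 30 from 21 and 28.** The cuts are at C11′=C12′ and C11=C12. They place all four stereocentres in two C20 end groups and leave the symmetrical dialdehyde 28 as the centre. Because the ends differ, 28 is olefinated once in excess and then a second time. Each Wittig reaction must give a disubstituted alkene that can be equilibrated to E.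

**21 from 20, 19 and 18; 27 from 26 and 25.** The C11–P bond comes from a tertiary bis-allylic carbinol with allylic transposition, the C9–C10 bond from a vinyl-metal addition to a methyl ketone, and C7=C8 from olefination of a C7 aldehyde with a three-carbon stabilised ylide. None of these steps touches C6.

**25 from 24.** Ring B differs from ring A only at C6, so both end groups come from one enantiomeric series and C6 is inverted in the ring B branch alone. The inversion is placed at the enone 24 and not at aldehyde 23: the enolate of 23 can reprotonate at C4 and slide into the conjugated C5=C6 enal, whereas the vinylogous enolate of 24 is expected to return mainly to the C6-protonated enones. The forward step is a thermodynamic equilibration toward the trans ring.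

**19 from 18, 17 and 16; 24 from 23, 22 and 16.** Both arms are cut at C2″=C3″. One aldehyde, 16, then serves both rings; only the ylide differs (a non-stabilised isopropylidene ylide for ring A, a stabilised E-selective ester ylide for ring B). The free C7 alcohol is oxidised after the arm is in place.

**16 from 14, 13 and 11; 11 from 10.** In 10 the three carbons C1″, C5-carboxyl and C7 are all carbonyl carbons and must be told apart. C1″ (the only aldehyde) is extended by one carbon as an enol ether, which masks the future arm aldehyde. The C5 ester is reduced beside the C7 carboxylate and closed onto it as the allylic lactone 13; cleaving its allylic C–O bond with hydride turns the C5 carboxyl carbon into the C5 methyl and returns the C7 acid. No protecting group is needed.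

**10 from 8.** C1″ and C7 are reconnected as the double bond of a silyl enol ether. Forward, ozonolysis must cleave this electron-rich, strained alkene and spare the enoate; it delivers C7 as an acid and C1″ as an aldehyde.

**8 from 2 and 6.** The bonds C5–C6 and C2–C3 are cut, which is a [4+3] disconnection of the bicycle into a five-carbon diene and a three-carbon vinylcarbenoid. This is the only step that creates stereocentres; it must give one enantiomer and the regiochemistry that puts the silyloxy carbon next to C6.

**2 from 1; 6 from 5, 4 and 3.** The diene is the silyl dienol ether of a commercial enone; the vinyldiazoester follows from an acetoacetate by diazo transfer, reduction and dehydration.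

## Alternatives that were turned down

**Alternative 1: Ireland–Claisen ring contraction across C2–C3.**
- Disconnection: the carbocycle A2 (cis-6-(benzyloxymethyl)-2,2,5-trimethylcyclohex-4-ene-1-carboxylic acid; carboxyl carbon = C1″, benzyloxymethyl carbon = C7) is opened at C2–C3 to the six-membered vinyl lactone A1. In A1 the carbonyl carbon is C1″, the α-carbon C2 and the vinyl-bearing tertiary carbinol carbon C5.
- Key step: the silyl ketene acetal of A1 rearranges [3,3] through a boat. C2 bonds to the vinyl terminus C3, the double bond moves to C4=C5, and the carboxyl group is released.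
- For: the C5 methyl and the C4=C5 alkene are in place at once, and C7 and C1″ arrive at different oxidation levels. On this point it is stronger than the chosen route, which has to sort three carbonyl groups after ozonolysis. The cis relation follows stereospecifically if the vinyl group of A1 is trans to the benzyloxymethyl group.
- Against: A1 contains a fully substituted carbinol stereocentre next to C6 and one bond from the quaternary C1. It has to be made as one diastereomer and one enantiomer over several steps, and that centre is destroyed in the key step. The enolate of a tertiary allylic ester can also eliminate. Ring B would need C6 inverted while it carries an ether, which costs further redox steps.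
- Comparison: the chosen route reaches its key-step precursor in one step and sets both ring stereocentres in one catalytic event. It pays with more functional-group work afterwards.

**Alternative 2: cationic closure of C1–C6 on a chiral-pool chain.**
- Disconnection: the ionone A5 (cis-2-(2-acetoxyethyl)-α-ionone) is opened at C1–C6 to the acyclic trienone A4, whose C2 stereocentre and isopropenyl group come from (R)-limonene A3 by cleavage of its ring double bond.
- Key step: a Lewis or protic acid protonates the isopropenyl group of A4. The C1 cation is captured by C6 of the dienone and a proton is lost from C4.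
- For: C2 comes from a cheap terpene without a chiral catalyst, and A5 already carries C7 to C10. In absolute stereocontrol at C2 and in step economy toward the phosphonium salt this alternative is as strong or stronger.
- Against: C6 is set only by the conformational preference of the cyclisation, and proton loss can occur toward C4, C6 or the C5 methyl. Mixtures of ring configuration and alkene position are to be expected next to an acid-sensitive dienone. The cis ring is the likely kinetic product, so ring B would need the same epimerisation as in the chosen route.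
- Comparison: the chosen strategy makes the cis relation a geometric necessity and fixes the alkene position by a pericyclic step.

**Alternative 3: ring-closing metathesis with diastereotopic allyl groups.**
- Disconnection: the ring A7 (trans-2-allyl-α-cyclogeranyl benzyl ether) is opened at C4=C5 to the triene A6, which carries an isopropenyl group on C6 and two allyl groups on C2.
- Key step: a ruthenium alkylidene catalyst joins the isopropenyl group with one of the two allyl groups, closing the cyclohexene and fixing C2.
- For: the alkene position is unambiguous, and the remaining allyl group could be turned into either arm by cross-metathesis. That is shorter than the homologation and Wittig sequence used here.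
- Against: C2 is set by a choice between two diastereotopic groups under the influence of C6 across a quaternary carbon, which is a weak bias and gives no access to the cis ring A. The two allyl groups can also close on each other to a cyclopentene faster than either engages the hindered 1,1-disubstituted alkene. A6 still needs its own asymmetric synthesis.
- Comparison: the chosen route takes longer for the arms but has firm control of both ring stereocentres.

Key step: step 5

Assumption: the sense of induction of Rh2(DOSP)4 with diene 2 is to be established on the first run; the route is written for the enantiomer of the catalyst that delivers 8.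

Remark: 11 to 15 are carried as E/Z mixtures at the enol ether double bond, which disappears in step 10; 20 and 26 are mixtures at the carbinol carbon, which is lost in steps 15 and 21.

## Route

Step 1
Reactants: 1 4,4-dimethylcyclopent-2-en-1-one
Product: 2 2-(tert-butyldimethylsilyloxy)-5,5-dimethylcyclopenta-1,3-diene
Conditions: t-BuMe2SiOTf, Et3N, CH2Cl2, 0 °C; filtration through basic Al2O3, distillation
Reagents that add atoms: tert-butyldimethylsilyl trifluoromethanesulfonate, CC(C)(C)[Si](C)(C)OS(=O)(=O)C(F)(F)F
Why: Soft enolisation and O-silylation (silyl enol ether formation); the γ-carbon is quaternary, so only the α′-CH2 can be deprotonated and the cross-conjugated dienol ether is the only possible product.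

Step 2
Reactants: 3 methyl acetoacetate
Product: 4 methyl 2-diazo-3-oxobutanoate
Conditions: 4-AcNHC6H4SO2N3, Et3N, MeCN, 0 °C → rt
Reagents that add atoms: 4-acetamidobenzenesulfonyl azide, CC(=O)Nc1ccc(cc1)S(=O)(=O)N=[N+]=[N-]
Why: Regitz diazo transfer to an activated methylene group; the sulfonamide by-product is removed by filtration.

Step 3
Reactants: 4 methyl 2-diazo-3-oxobutanoate
Product: 5 methyl 2-diazo-3-hydroxybutanoate (racemic)
Conditions: NaBH4, MeOH, 0 °C
Reagents that add atoms: none
Why: Chemoselective borohydride reduction of the ketone; the diazo group and the ester are inert, and the new stereocentre is removed in the next step.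

Step 4
Reactants: 5 methyl 2-diazo-3-hydroxybutanoate
Product: 6 methyl 2-diazobut-3-enoate
Conditions: POCl3, Et3N, CH2Cl2, 0 °C; cold pentane solution used at once
Reagents that add atoms: none
Why: Dehydration through the dichlorophosphate (β-elimination) gives the vinyldiazoester; it is kept cold and used directly because it slowly electrocyclises to a pyrazole.

Step 5
Reactants: 2 2-(tert-butyldimethylsilyloxy)-5,5-dimethylcyclopenta-1,3-diene; 6 methyl 2-diazobut-3-enoate
Product: 8 methyl (1S,5R)-7-(tert-butyldimethylsilyloxy)-8,8-dimethylbicyclo[3.2.1]octa-2,6-diene-2-carboxylate, via divinylcyclopropane 7 (not isolated)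
Conditions: Rh2(DOSP)4 (1 mol %, enantiomer chosen for (1S,5R)-8), 2 (2 equiv), slow addition of 6, pentane, −78 °C → rt
Reagents that add atoms: none
Why: Rh2(DOSP)4 (divalent rhodium) decomposes 6 to a rhodium-bound vinylcarbenoid, a donor/acceptor carbenoid that adds to the silyl enol ether double bond of 2, bonding first to the unsubstituted enol ether carbon (the later C6) while positive charge builds on the silyloxy carbon, and closes to the cis-divinylcyclopropane 7 with the vinyl group over the five-membered ring. Cope rearrangement of 7 through the only accessible boat transition state breaks the cyclopropane bond between the two vinyl-bearing carbons and joins the vinyl terminus to the far diene terminus (C2–C3), so the seven-membered ring is closed by ring expansion of the cyclopropane and, across the CMe2 bridge, the six-membered ring C1–C6 is closed at the same time with its double bond already at C4=C5. The closest known reaction type is the tandem cyclopropanation/Cope rearrangement (formal [4+3] cycloaddition) of vinyldiazoacetates with cyclopentadiene and with 2-silyloxy dienes under dirhodium tetraprolinate catalysis. The C6 stereocentre is set in the cyclopropanation, where the chiral prolinate ligands select the face of attack; the C2 stereocentre follows in the concerted Cope step and can only be cis to C6, because the three-carbon bridge must span one face of the cyclopentene. The step needs site selectivity for the enol ether over the other double bond of 2 (secured by the oxygen donor), endo placement of the vinyl group (the normal preference of donor/acceptor carbenoids, ester away from the alkene substituents, and a condition of the Cope step), and enantioselectivity, which rests on the catalyst in a hydrocarbon solvent at low temperature. The quaternary carbon of 2 excludes 1,5-hydrogen shifts and holds the diene s-cis, but it also flanks both diene termini, which is the main uncertainty. Slow addition of 6 to an excess of 2 should keep carbenoid dimerisation and the electrocyclisation of 6 in check.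

Step 6
Reactants: 8 methyl (1S,5R)-7-(tert-butyldimethylsilyloxy)-8,8-dimethylbicyclo[3.2.1]octa-2,6-diene-2-carboxylate
Product: 10 (1S,5S)-5-formyl-2-(methoxycarbonyl)-6,6-dimethylcyclohex-2-ene-1-carboxylic acid, via silyl ester 9 (not isolated)
Conditions: O3, CH2Cl2/MeOH, −78 °C (Sudan red 7B end-point); Me2S, −78 °C → rt; then AcOH/THF/H2O, rt
Reagents that add atoms: ozone, [O-][O+]=O
Why: Ozonolysis (Criegee mechanism) of the electron-rich, strained silyl enol ether is far faster than attack on the electron-poor enoate; the silyloxy carbon leaves as a silyl ester (C7, hydrolysed to the acid) and the CH carbon as an aldehyde (C1″), so the two termini are differentiated and the cis relation of C2 and C6 is kept.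

Step 7
Reactants: 10 (1S,5S)-5-formyl-2-(methoxycarbonyl)-6,6-dimethylcyclohex-2-ene-1-carboxylic acid
Product: 11 (1S,5R)-2-(methoxycarbonyl)-5-(2-methoxyethenyl)-6,6-dimethylcyclohex-2-ene-1-carboxylic acid (E/Z mixture)
Conditions: MeOCH2PPh3Cl, KN(SiMe3)2 (3 equiv of ylide), THF, 0 °C; 10, −78 °C → 0 °C; work-up at pH 5
Reagents that add atoms: (methoxymethyl)triphenylphosphonium chloride, COC[P+](c1ccccc1)(c1ccccc1)c1ccccc1.[Cl-]
Why: Wittig one-carbon homologation of the aldehyde; the first equivalent of ylide turns the acid into its carboxylate, which shields C6–H from deprotonation, and the hindered C2–H next to the quaternary carbon should survive the short exposure at low temperature.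

Step 8
Reactants: 11 (1S,5R)-2-(methoxycarbonyl)-5-(2-methoxyethenyl)-6,6-dimethylcyclohex-2-ene-1-carboxylic acid
Product: 13 (6R,7aS)-6-(2-methoxyethenyl)-7,7-dimethyl-5,6,7,7a-tetrahydro-2-benzofuran-1(3H)-one, via hydroxy acid 12 (not isolated)
Conditions: i-Bu2AlH (excess), CH2Cl2, −78 °C → −40 °C; aq. potassium sodium tartrate; then PPh3, i-PrO2CN=NCO2i-Pr, THF, 0 °C
Reagents that add atoms: none
Why: The aluminium carboxylate of the hindered acid resists i-Bu2AlH at low temperature while the conjugated ester is reduced 1,2 to the allylic alcohol; Mitsunobu lactonisation then activates that alcohol and the neighbouring carboxylate displaces it (5-exo closure at a primary allylic carbon), without activating the acyl group and thus without risk to C6.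

Step 9
Reactants: 13 (6R,7aS)-6-(2-methoxyethenyl)-7,7-dimethyl-5,6,7,7a-tetrahydro-2-benzofuran-1(3H)-one
Product: 14 (1R,5R)-5-(2-methoxyethenyl)-2,6,6-trimethylcyclohex-2-ene-1-carboxylic acid
Conditions: Pd(PPh3)4 (5 mol %), NaBH4, DME, 0 °C → rt; pH 5 buffer
Reagents that add atoms: none
Why: Palladium-catalysed allylic hydrogenolysis: Pd(PPh3)4 (zerovalent palladium) ionises the allylic lactone C–O bond to a π-allyl complex with the carboxylate as tethered leaving group (Tsuji–Trost type), and borohydride delivers hydride to the less hindered primary terminus, giving the C5 methyl and restoring C4=C5; reclosure of the carboxylate only regenerates 13.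

Step 10
Reactants: 14 (1R,5R)-5-(2-methoxyethenyl)-2,6,6-trimethylcyclohex-2-ene-1-carboxylic acid
Product: 16 2-[(1R,3R)-3-(hydroxymethyl)-2,2,4-trimethylcyclohex-4-en-1-yl]acetaldehyde, via enol ether alcohol 15 (not isolated)
Conditions: LiAlH4, THF, 0 °C → reflux; then 1 M HCl, THF, 0 °C → rt
Reagents that add atoms: water, O
Why: Hydride reduction of the carboxylic acid to the primary alcohol, then acid hydrolysis of the enol ether, which protonates at C1″ and releases the arm aldehyde at C2″; the stereocentres carry no carbonyl group in this step.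

Step 11
Reactants: 16 2-[(1R,3R)-3-(hydroxymethyl)-2,2,4-trimethylcyclohex-4-en-1-yl]acetaldehyde
Product: 17 [(1R,5S)-2,6,6-trimethyl-5-(3-methylbut-2-en-1-yl)cyclohex-2-en-1-yl]methanol
Conditions: i-PrPPh3I, n-BuLi, THF, 0 °C (2.5 equiv of ylide); 16, −78 °C → rt
Reagents that add atoms: isopropyltriphenylphosphonium iodide, CC(C)[P+](c1ccccc1)(c1ccccc1)c1ccccc1.[I-]
Why: Wittig olefination with a non-stabilised ylide completes the 3-methylbut-2-enyl arm; one equivalent is consumed by the hydroxyl, and no alkene geometry arises because the new carbon carries two methyl groups.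

Step 12
Reactants: 17 [(1R,5S)-2,6,6-trimethyl-5-(3-methylbut-2-en-1-yl)cyclohex-2-en-1-yl]methanol
Product: 18 (1R,5S)-2,6,6-trimethyl-5-(3-methylbut-2-en-1-yl)cyclohex-2-ene-1-carbaldehyde
Conditions: Dess–Martin periodinane, NaHCO3, CH2Cl2, 0 °C; used directly
Reagents that add atoms: none
Why: Dess–Martin oxidation is neutral and base-free, so the cis C6 stereocentre of the β,γ-unsaturated aldehyde is not exposed to enolisation.

Step 13
Reactants: 18 (1R,5S)-2,6,6-trimethyl-5-(3-methylbut-2-en-1-yl)cyclohex-2-ene-1-carbaldehyde
Product: 19 (E)-4-[(1R,5S)-2,6,6-trimethyl-5-(3-methylbut-2-en-1-yl)cyclohex-2-en-1-yl]but-3-en-2-one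
Conditions: Ph3P=CHCOMe, toluene, 90 °C
Reagents that add atoms: 1-(triphenyl-λ5-phosphanylidene)propan-2-one, CC(=O)C=P(c1ccccc1)(c1ccccc1)c1ccccc1
Why: Wittig reaction with a stabilised ylide gives the E-enone (C7=C8) under neutral conditions; the ylide is too weak a base to epimerise C6, so the cis ring of ring A is kept.

Step 14
Reactants: 19 (E)-4-[(1R,5S)-2,6,6-trimethyl-5-(3-methylbut-2-en-1-yl)cyclohex-2-en-1-yl]but-3-en-2-one
Product: 20 (E)-3-methyl-1-[(1R,5S)-2,6,6-trimethyl-5-(3-methylbut-2-en-1-yl)cyclohex-2-en-1-yl]penta-1,4-dien-3-ol (both carbinol epimers)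
Conditions: CH2=CHMgBr, THF, −20 °C → 0 °C; aq. NH4Cl
Reagents that add atoms: vinylmagnesium bromide, C=C[Mg]Br
Why: Grignard 1,2-addition to the methyl ketone forms the C9–C10 bond; addition is faster than γ-deprotonation at C6, as in the preparation of vinyl carbinols from ionone-type enones.

Step 15
Reactants: 20 (E)-3-methyl-1-[(1R,5S)-2,6,6-trimethyl-5-(3-methylbut-2-en-1-yl)cyclohex-2-en-1-yl]penta-1,4-dien-3-ol
Product: 21 {(2E,4E)-3-methyl-5-[(1R,5S)-2,6,6-trimethyl-5-(3-methylbut-2-en-1-yl)cyclohex-2-en-1-yl]penta-2,4-dien-1-yl}triphenylphosphonium bromide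
Conditions: PPh3·HBr, MeOH, rt; crystallisation
Reagents that add atoms: triphenylphosphine hydrobromide, Br.c1ccc(cc1)P(c1ccccc1)c1ccccc1
Why: The tertiary bis-allylic alcohol ionises under the mild acid to a pentadienyl cation that the phosphine captures at the primary terminus (allylic transposition); the isolated trisubstituted alkenes of the ring and the arm are not protonated under these conditions.

Step 16
Reactants: 16 2-[(1R,3R)-3-(hydroxymethyl)-2,2,4-trimethylcyclohex-4-en-1-yl]acetaldehyde
Product: 22 methyl (E)-4-[(1R,3R)-3-(hydroxymethyl)-2,2,4-trimethylcyclohex-4-en-1-yl]-2-methylbut-2-enoate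
Conditions: Ph3P=C(Me)CO2Me, CH2Cl2, rt → 40 °C
Reagents that add atoms: methyl 2-(triphenyl-λ5-phosphanylidene)propanoate, COC(=O)C(C)=P(c1ccccc1)(c1ccccc1)c1ccccc1
Why: Wittig reaction with a stabilised ylide gives the trisubstituted E-enoate, which fixes the geometry of the later hydroxylated arm; the free alcohol does not interfere.

Step 17
Reactants: 22 methyl (E)-4-[(1R,3R)-3-(hydroxymethyl)-2,2,4-trimethylcyclohex-4-en-1-yl]-2-methylbut-2-enoate
Product: 23 methyl (E)-4-[(1R,3R)-3-formyl-2,2,4-trimethylcyclohex-4-en-1-yl]-2-methylbut-2-enoate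
Conditions: Dess–Martin periodinane, NaHCO3, CH2Cl2, 0 °C; used directly
Reagents that add atoms: none
Why: Dess–Martin oxidation of the hindered primary alcohol under neutral conditions, as in step 12.

Step 18
Reactants: 23 methyl (E)-4-[(1R,3R)-3-formyl-2,2,4-trimethylcyclohex-4-en-1-yl]-2-methylbut-2-enoate
Product: 24 methyl (E)-2-methyl-4-{(1R,3R)-2,2,4-trimethyl-3-[(E)-3-oxobut-1-en-1-yl]cyclohex-4-en-1-yl}but-2-enoate (cis ring)
Conditions: Ph3P=CHCOMe, toluene, 90 °C
Reagents that add atoms: 1-(triphenyl-λ5-phosphanylidene)propan-2-one, CC(=O)C=P(c1ccccc1)(c1ccccc1)c1ccccc1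
Why: Wittig reaction with the stabilised ylide, E-selective, as in step 13; the ylide does not react with the enoate.

Step 19
Reactants: 24 methyl (E)-2-methyl-4-{(1R,3R)-2,2,4-trimethyl-3-[(E)-3-oxobut-1-en-1-yl]cyclohex-4-en-1-yl}but-2-enoate
Product: 25 methyl (E)-2-methyl-4-{(1R,3S)-2,2,4-trimethyl-3-[(E)-3-oxobut-1-en-1-yl]cyclohex-4-en-1-yl}but-2-enoate (trans ring)
Conditions: NaOMe (cat.), MeOH, rt, to equilibrium; chromatography, 24 recycled
Reagents that add atoms: none
Why: Base-mediated epimerisation through the vinylogous enolate (deprotonation at the doubly allylic C6, γ to the ketone); the trans isomer should be favoured because the C6 side chain can then sit pseudoaxial, away from the C5 methyl, while the C2 arm stays equatorial, whereas the cis isomer must place both groups syn-diaxial or push the side chain against the C5 methyl. The cis-to-trans change of α-irone (2-methyl-α-ionone) in base is the close analogy, and the methyl ester of the arm is unchanged in NaOMe/MeOH.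

Step 20
Reactants: 25 methyl (E)-2-methyl-4-{(1R,3S)-2,2,4-trimethyl-3-[(E)-3-oxobut-1-en-1-yl]cyclohex-4-en-1-yl}but-2-enoate
Product: 26 methyl (E)-4-{(1R,3S)-3-[(E)-3-hydroxy-3-methylpenta-1,4-dien-1-yl]-2,2,4-trimethylcyclohex-4-en-1-yl}-2-methylbut-2-enoate (both carbinol epimers)
Conditions: CH2=CHMgBr, CeCl3, THF, −78 °C; aq. NH4Cl
Reagents that add atoms: vinylmagnesium bromide, C=C[Mg]Br
Why: Grignard 1,2-addition in its organocerium variant, which is selective for the ketone over the α-methyl-substituted conjugated ester at low temperature and suppresses enolisation.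

Step 21
Reactants: 26 methyl (E)-4-{(1R,3S)-3-[(E)-3-hydroxy-3-methylpenta-1,4-dien-1-yl]-2,2,4-trimethylcyclohex-4-en-1-yl}-2-methylbut-2-enoate
Product: 27 {(2E,4E)-5-[(1S,5R)-5-((E)-4-methoxy-3-methyl-4-oxobut-2-en-1-yl)-2,6,6-trimethylcyclohex-2-en-1-yl]-3-methylpenta-2,4-dien-1-yl}triphenylphosphonium bromide
Conditions: PPh3·HBr, MeOH, rt; crystallisation
Reagents that add atoms: triphenylphosphine hydrobromide, Br.c1ccc(cc1)P(c1ccccc1)c1ccccc1
Why: Phosphonium salt formation with allylic transposition as in step 15; the arm is an ester at this stage and cannot ionise, which is the reason for carrying it at this oxidation level.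

Step 22
Reactants: 21 {(2E,4E)-3-methyl-5-[(1R,5S)-2,6,6-trimethyl-5-(3-methylbut-2-en-1-yl)cyclohex-2-en-1-yl]penta-2,4-dien-1-yl}triphenylphosphonium bromide; 28 (2E,4E,6E)-2,7-dimethylocta-2,4,6-trienedial
Product: 30 (2S,6R)-2-(3-methylbut-2-en-1-yl)-12′-apo-ε-caroten-12′-al (all-E), via phosphorus ylide 29 (not isolated)
Conditions: 28 (4 equiv), NaOMe, CH2Cl2/MeOH, 0 °C → rt, slow addition of 21; then heptane, reflux (Z → E), Ar, dark
Reagents that add atoms: none
Why: Wittig reaction of the semi-stabilised dienyl ylide with one aldehyde group of the symmetrical dialdehyde, kept to single olefination by the excess of 28 (recovered); the new C11=C12 bond forms as an E/Z mixture that is equilibrated thermally to E, the usual practice with carotenoid polyenes.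

Step 23
Reactants: 30 (2S,6R)-2-(3-methylbut-2-en-1-yl)-12′-apo-ε-caroten-12′-al; 27 {(2E,4E)-5-[(1S,5R)-5-((E)-4-methoxy-3-methyl-4-oxobut-2-en-1-yl)-2,6,6-trimethylcyclohex-2-en-1-yl]-3-methylpenta-2,4-dien-1-yl}triphenylphosphonium bromide
Product: 32 methyl (E)-2-methyl-4-[(2S,6R,2′R,6′S)-2-(3-methylbut-2-en-1-yl)-ε,ε-caroten-2′-yl]but-2-enoate (all-E), via phosphorus ylide 31 (not isolated)
Conditions: NaOMe, CH2Cl2/MeOH, rt; then heptane/EtOH, reflux (Z → E); crystallisation, Ar, dark
Reagents that add atoms: none
Why: Second Wittig reaction forms C11′=C12′ and completes the C50 skeleton; the methyl ester is unchanged by NaOMe in MeOH, and thermal equilibration should give the all-E chain.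

Step 24
Reactants: 32 methyl (E)-2-methyl-4-[(2S,6R,2′R,6′S)-2-(3-methylbut-2-en-1-yl)-ε,ε-caroten-2′-yl]but-2-enoate
Product: 33 (2S,6R,2′R,6′S)-2-(3-methylbut-2-en-1-yl)-2′-[(E)-4-hydroxy-3-methylbut-2-en-1-yl]-ε,ε-carotene (target)
Conditions: i-Bu2AlH, CH2Cl2/toluene, −78 °C; aq. potassium sodium tartrate; Ar, dark
Reagents that add atoms: none
Why: Hydride 1,2-reduction of the conjugated ester to the primary allylic alcohol; the hydrocarbon polyene is inert to i-Bu2AlH, and the E geometry of the arm is retained.

## Compound list

1 | 4,4-dimethylcyclopent-2-en-1-one | CC1(C)CC(=O)C=C1 | starting material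
2 | 2-(tert-butyldimethylsilyloxy)-5,5-dimethylcyclopenta-1,3-diene | CC1(C)C=CC(O[Si](C)(C)C(C)(C)C)=C1 | intermediate
3 | methyl acetoacetate | COC(=O)CC(C)=O | starting material
4 | methyl 2-diazo-3-oxobutanoate | COC(=O)C(=[N+]=[N-])C(C)=O | intermediate
5 | methyl 2-diazo-3-hydroxybutanoate (racemic) | COC(=O)C(=[N+]=[N-])C(C)O | intermediate
6 | methyl 2-diazobut-3-enoate | C=CC(=[N+]=[N-])C(=O)OC | intermediate
7 | methyl 1-(tert-butyldimethylsilyloxy)-4,4-dimethyl-6-vinylbicyclo[3.1.0]hex-2-ene-6-carboxylate (vinyl endo, cis-divinylcyclopropane) | C=C[C@]1(C(=O)OC)[C@@H]2C(C)(C)C=C[C@]12O[Si](C)(C)C(C)(C)C | intermediate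
8 | methyl (1S,5R)-7-(tert-butyldimethylsilyloxy)-8,8-dimethylbicyclo[3.2.1]octa-2,6-diene-2-carboxylate | CC(C)(C)[Si](C)(C)OC1=C[C@H]2CC=C(C(=O)OC)[C@@H]1C2(C)C | intermediate
9 | tert-butyldimethylsilyl ester of 10 | O=C[C@H]1CC=C(C(=O)OC)[C@@H](C(=O)O[Si](C)(C)C(C)(C)C)C1(C)C | intermediate
10 | (1S,5S)-5-formyl-2-(methoxycarbonyl)-6,6-dimethylcyclohex-2-ene-1-carboxylic acid (cis) | O=C[C@H]1CC=C(C(=O)OC)[C@@H](C(=O)O)C1(C)C | intermediate
11 | (1S,5R)-2-(methoxycarbonyl)-5-(2-methoxyethenyl)-6,6-dimethylcyclohex-2-ene-1-carboxylic acid (E/Z) | COC=C[C@H]1CC=C(C(=O)OC)[C@@H](C(=O)O)C1(C)C | intermediate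
12 | (1S,5R)-2-(hydroxymethyl)-5-(2-methoxyethenyl)-6,6-dimethylcyclohex-2-ene-1-carboxylic acid | COC=C[C@H]1CC=C(CO)[C@@H](C(=O)O)C1(C)C | intermediate
13 | (6R,7aS)-6-(2-methoxyethenyl)-7,7-dimethyl-5,6,7,7a-tetrahydro-2-benzofuran-1(3H)-one | COC=C[C@H]1CC=C2COC(=O)[C@H]2C1(C)C | intermediate
14 | (1R,5R)-5-(2-methoxyethenyl)-2,6,6-trimethylcyclohex-2-ene-1-carboxylic acid | COC=C[C@H]1CC=C(C)[C@@H](C(=O)O)C1(C)C | intermediate
15 | [(1R,5R)-5-(2-methoxyethenyl)-2,6,6-trimethylcyclohex-2-en-1-yl]methanol | COC=C[C@H]1CC=C(C)[C@@H](CO)C1(C)C | intermediate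
16 | 2-[(1R,3R)-3-(hydroxymethyl)-2,2,4-trimethylcyclohex-4-en-1-yl]acetaldehyde | O=CC[C@H]1CC=C(C)[C@@H](CO)C1(C)C | intermediate
17 | [(1R,5S)-2,6,6-trimethyl-5-(3-methylbut-2-en-1-yl)cyclohex-2-en-1-yl]methanol | CC(C)=CC[C@H]1CC=C(C)[C@@H](CO)C1(C)C | intermediate
18 | (1R,5S)-2,6,6-trimethyl-5-(3-methylbut-2-en-1-yl)cyclohex-2-ene-1-carbaldehyde | CC(C)=CC[C@H]1CC=C(C)[C@@H](C=O)C1(C)C | intermediate
19 | (E)-4-[(1R,5S)-2,6,6-trimethyl-5-(3-methylbut-2-en-1-yl)cyclohex-2-en-1-yl]but-3-en-2-one | CC(C)=CC[C@H]1CC=C(C)[C@@H](/C=C/C(C)=O)C1(C)C | intermediate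
20 | (E)-3-methyl-1-[(1R,5S)-2,6,6-trimethyl-5-(3-methylbut-2-en-1-yl)cyclohex-2-en-1-yl]penta-1,4-dien-3-ol (carbinol epimers) | CC(C)=CC[C@H]1CC=C(C)[C@@H](/C=C/C(C)(O)C=C)C1(C)C | intermediate
21 | {(2E,4E)-3-methyl-5-[(1R,5S)-2,6,6-trimethyl-5-(3-methylbut-2-en-1-yl)cyclohex-2-en-1-yl]penta-2,4-dien-1-yl}triphenylphosphonium bromide | CC(C)=CC[C@H]1CC=C(C)[C@@H](/C=C/C(C)=C/C[P+](c2ccccc2)(c2ccccc2)c2ccccc2)C1(C)C.[Br-] | intermediate
22 | methyl (E)-4-[(1R,3R)-3-(hydroxymethyl)-2,2,4-trimethylcyclohex-4-en-1-yl]-2-methylbut-2-enoate | COC(=O)/C(C)=C/C[C@H]1CC=C(C)[C@@H](CO)C1(C)C | intermediate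
23 | methyl (E)-4-[(1R,3R)-3-formyl-2,2,4-trimethylcyclohex-4-en-1-yl]-2-methylbut-2-enoate | COC(=O)/C(C)=C/C[C@H]1CC=C(C)[C@@H](C=O)C1(C)C | intermediate
24 | methyl (E)-2-methyl-4-{(1R,3R)-2,2,4-trimethyl-3-[(E)-3-oxobut-1-en-1-yl]cyclohex-4-en-1-yl}but-2-enoate (cis) | COC(=O)/C(C)=C/C[C@H]1CC=C(C)[C@@H](/C=C/C(C)=O)C1(C)C | intermediate
25 | methyl (E)-2-methyl-4-{(1R,3S)-2,2,4-trimethyl-3-[(E)-3-oxobut-1-en-1-yl]cyclohex-4-en-1-yl}but-2-enoate (trans) | COC(=O)/C(C)=C/C[C@H]1CC=C(C)[C@H](/C=C/C(C)=O)C1(C)C | intermediate
26 | methyl (E)-4-{(1R,3S)-3-[(E)-3-hydroxy-3-methylpenta-1,4-dien-1-yl]-2,2,4-trimethylcyclohex-4-en-1-yl}-2-methylbut-2-enoate (carbinol epimers) | COC(=O)/C(C)=C/C[C@H]1CC=C(C)[C@H](/C=C/C(C)(O)C=C)C1(C)C | intermediate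
27 | {(2E,4E)-5-[(1S,5R)-5-((E)-4-methoxy-3-methyl-4-oxobut-2-en-1-yl)-2,6,6-trimethylcyclohex-2-en-1-yl]-3-methylpenta-2,4-dien-1-yl}triphenylphosphonium bromide | COC(=O)/C(C)=C/C[C@H]1CC=C(C)[C@H](/C=C/C(C)=C/C[P+](c2ccccc2)(c2ccccc2)c2ccccc2)C1(C)C.[Br-] | intermediate
28 | (2E,4E,6E)-2,7-dimethylocta-2,4,6-trienedial | O=C/C(C)=C/C=C/C=C(C)/C=O | starting material
29 | ylide of 21, (2E,4E)-dienylidene-triphenylphosphorane | CC(C)=CC[C@H]1CC=C(C)[C@@H](/C=C/C(C)=C/C=P(c2ccccc2)(c2ccccc2)c2ccccc2)C1(C)C | intermediate
30 | (2S,6R)-2-(3-methylbut-2-en-1-yl)-12′-apo-ε-caroten-12′-al (all-E C30 aldehyde) | CC(C)=CC[C@H]1CC=C(C)[C@@H](/C=C/C(C)=C/C=C/C(C)=C/C=C/C=C(C)/C=O)C1(C)C | intermediate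
31 | ylide of 27, (2E,4E)-dienylidene-triphenylphosphorane | COC(=O)/C(C)=C/C[C@H]1CC=C(C)[C@H](/C=C/C(C)=C/C=P(c2ccccc2)(c2ccccc2)c2ccccc2)C1(C)C | intermediate
32 | methyl (E)-2-methyl-4-[(2S,6R,2′R,6′S)-2-(3-methylbut-2-en-1-yl)-ε,ε-caroten-2′-yl]but-2-enoate (all-E) | CC(C)=CC[C@H]1CC=C(C)[C@@H](/C=C/C(C)=C/C=C/C(C)=C/C=C/C=C(C)/C=C/C=C(C)/C=C/[C@H]2C(C)=CC[C@H](C/C=C(\C)C(=O)OC)C2(C)C)C1(C)C | intermediate
33 | (2S,6R,2′R,6′S)-2-(3-methylbut-2-en-1-yl)-2′-[(E)-4-hydroxy-3-methylbut-2-en-1-yl]-ε,ε-carotene | CC(C)=CC[C@H]1CC=C(C)[C@@H](/C=C/C(C)=C/C=C/C(C)=C/C=C/C=C(C)/C=C/C=C(C)/C=C/[C@H]2C(C)=CC[C@H](C/C=C(\C)CO)C2(C)C)C1(C)C | target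

## Step count and risks

Total: 24 steps. Longest linear sequence: 17 steps (3 → 6 → 8 → 16 → 27 → 32 → 33; the path through 21 and 30 is equally long).

**Step 5 (key step).** The cyclopropanation may be slowed by the quaternary carbon that flanks both diene termini, so that carbenoid dimerisation or decay of 6 takes over; the enantioselectivity established for unhindered dienes may also not carry over. Attack at the other double bond would give the regioisomeric bridge. Fallback: the enantioselective catalysis is given up for resolution. Setting out from 2 and 6, the small achiral catalyst Rh2(O2CCMe3)4 (dirhodium tetrapivalate, divalent rhodium) in CH2Cl2 at rt should pass through the racemic cyclopropane F1 to the racemic adduct F2. F2 is resolved by preparative chromatography on a chiral stationary phase (cellulose tris(3,5-dimethylphenylcarbamate)), and the fallback returns to the route at 8.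

**Step 19.** The extended enolate may reprotonate at C4 or C8 rather than at C6, so the ring double bond may drift into conjugation (C5=C6) or to the exocyclic position before the cis/trans equilibrium is reached; the equilibrium may also be less one-sided than expected. Fallback: ring B is made from the mirror-image series and inverted at C2, which is not allylic and cannot drift.
- Setting out from 2 and 6, the enantiomer of Rh2(DOSP)4 opposite to that chosen in step 5 gives, through the cyclopropane F3, the enantiomeric adduct F4.
- Ozonolysis as in step 6 gives, through the silyl ester F5, the aldehyde acid F6.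
- 1,8-Diazabicyclo[5.4.0]undec-7-ene in CH2Cl2 epimerises the aldehyde-bearing C2 of the carboxylate to the trans aldehyde acid F7, which has the ring B configuration.
- The chemistry of steps 7 to 10 then leads through the enol ether acid F8, the hydroxy acid F9, the lactone F10, the acid F11 and the enol ether alcohol F12 to the hydroxy aldehyde F13.
- Steps 16 and 17 give the hydroxy ester F14 and the trans aldehyde F15, and the Wittig reaction of step 18 brings the fallback back to the route at 25.

**Step 9.** Hydride may be delivered to the ring terminus C4 of the π-allyl complex, giving the exocyclic methylene isomer, or the basic medium may move the lactone double bond into conjugation. Fallback: the palladium chemistry is replaced by direct displacement. Setting out from the hydroxy acid 12 (step 8 stopped after the reduction), Me3SiCHN2 in MeOH/toluene gives the hydroxy ester F16. MsCl, LiCl and 2,4,6-collidine in DMF convert its allylic alcohol into the allylic chloride F17. LiBHEt3 in THF (−78 °C → rt) displaces the primary allylic chloride directly and reduces the ester; the fallback returns at 15, and the acid hydrolysis of step 10 follows.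

**Step 24.** The reduction is run on the fully assembled, light- and air-sensitive polyene, where over-exposure or work-up losses are most costly; the same ester also had to survive the vinyl addition of step 20. Fallback: the reduction is moved in front of the polyene assembly. Setting out from 26, i-Bu2AlH gives the diol F18. Ac2O/pyridine acetylates only the primary alcohol, giving F19. PPh3·HBr gives the acetoxy phosphonium salt F20. Its Wittig reaction with 30 (NaOMe, CH2Cl2/MeOH), through the ylide F21, should give the acetate F22, which is methanolysed by the excess NaOMe in the same flask; the fallback returns at 33.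

## Further compounds

F1 | step 5 | racemic methyl 1-(tert-butyldimethylsilyloxy)-4,4-dimethyl-6-vinylbicyclo[3.1.0]hex-2-ene-6-carboxylate (vinyl endo) | C=C[C@]1(C(=O)OC)[C@@H]2C(C)(C)C=C[C@]12O[Si](C)(C)C(C)(C)C.C=C[C@@]1(C(=O)OC)[C@H]2C(C)(C)C=C[C@@]12O[Si](C)(C)C(C)(C)C
F2 | step 5 | racemic methyl 7-(tert-butyldimethylsilyloxy)-8,8-dimethylbicyclo[3.2.1]octa-2,6-diene-2-carboxylate | CC(C)(C)[Si](C)(C)OC1=C[C@H]2CC=C(C(=O)OC)[C@@H]1C2(C)C.CC(C)(C)[Si](C)(C)OC1=C[C@@H]2CC=C(C(=O)OC)[C@H]1C2(C)C
F3 | step 19 | mirror image of 7 | C=C[C@@]1(C(=O)OC)[C@H]2C(C)(C)C=C[C@@]12O[Si](C)(C)C(C)(C)C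
F4 | step 19 | methyl (1R,5S)-7-(tert-butyldimethylsilyloxy)-8,8-dimethylbicyclo[3.2.1]octa-2,6-diene-2-carboxylate (mirror image of 8) | CC(C)(C)[Si](C)(C)OC1=C[C@@H]2CC=C(C(=O)OC)[C@H]1C2(C)C
F5 | step 19 | mirror image of 9 (silyl ester) | O=C[C@@H]1CC=C(C(=O)OC)[C@H](C(=O)O[Si](C)(C)C(C)(C)C)C1(C)C
F6 | step 19 | mirror image of 10 (cis aldehyde acid) | O=C[C@@H]1CC=C(C(=O)OC)[C@H](C(=O)O)C1(C)C
F7 | step 19 | trans-5-formyl-2-(methoxycarbonyl)-6,6-dimethylcyclohex-2-ene-1-carboxylic acid (ring B configuration) | O=C[C@H]1CC=C(C(=O)OC)[C@H](C(=O)O)C1(C)C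
F8 | step 19 | trans-2-(methoxycarbonyl)-5-(2-methoxyethenyl)-6,6-dimethylcyclohex-2-ene-1-carboxylic acid | COC=C[C@H]1CC=C(C(=O)OC)[C@H](C(=O)O)C1(C)C
F9 | step 19 | trans-2-(hydroxymethyl)-5-(2-methoxyethenyl)-6,6-dimethylcyclohex-2-ene-1-carboxylic acid | COC=C[C@H]1CC=C(CO)[C@H](C(=O)O)C1(C)C
F10 | step 19 | trans-6-(2-methoxyethenyl)-7,7-dimethyl-5,6,7,7a-tetrahydro-2-benzofuran-1(3H)-one | COC=C[C@H]1CC=C2COC(=O)[C@@H]2C1(C)C
F11 | step 19 | trans-5-(2-methoxyethenyl)-2,6,6-trimethylcyclohex-2-ene-1-carboxylic acid | COC=C[C@H]1CC=C(C)[C@H](C(=O)O)C1(C)C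
F12 | step 19 | [trans-5-(2-methoxyethenyl)-2,6,6-trimethylcyclohex-2-en-1-yl]methanol | COC=C[C@H]1CC=C(C)[C@H](CO)C1(C)C
F13 | step 19 | 2-[trans-3-(hydroxymethyl)-2,2,4-trimethylcyclohex-4-en-1-yl]acetaldehyde | O=CC[C@H]1CC=C(C)[C@H](CO)C1(C)C
F14 | step 19 | methyl (E)-4-[trans-3-(hydroxymethyl)-2,2,4-trimethylcyclohex-4-en-1-yl]-2-methylbut-2-enoate | COC(=O)/C(C)=C/C[C@H]1CC=C(C)[C@H](CO)C1(C)C
F15 | step 19 | methyl (E)-4-[trans-3-formyl-2,2,4-trimethylcyclohex-4-en-1-yl]-2-methylbut-2-enoate | COC(=O)/C(C)=C/C[C@H]1CC=C(C)[C@H](C=O)C1(C)C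
F16 | step 9 | methyl cis-2-(hydroxymethyl)-5-(2-methoxyethenyl)-6,6-dimethylcyclohex-2-ene-1-carboxylate | COC=C[C@H]1CC=C(CO)[C@@H](C(=O)OC)C1(C)C
F17 | step 9 | methyl cis-2-(chloromethyl)-5-(2-methoxyethenyl)-6,6-dimethylcyclohex-2-ene-1-carboxylate | COC=C[C@H]1CC=C(CCl)[C@@H](C(=O)OC)C1(C)C
F18 | step 24 | (E)-4-{trans-3-[(E)-3-hydroxy-3-methylpenta-1,4-dien-1-yl]-2,2,4-trimethylcyclohex-4-en-1-yl}-2-methylbut-2-en-1-ol | OC/C(C)=C/C[C@H]1CC=C(C)[C@H](/C=C/C(C)(O)C=C)C1(C)C
F19 | step 24 | primary acetate of F18 | CC(=O)OC/C(C)=C/C[C@H]1CC=C(C)[C@H](/C=C/C(C)(O)C=C)C1(C)C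
F20 | step 24 | {(2E,4E)-5-[trans-5-((E)-4-acetoxy-3-methylbut-2-en-1-yl)-2,6,6-trimethylcyclohex-2-en-1-yl]-3-methylpenta-2,4-dien-1-yl}triphenylphosphonium bromide | CC(=O)OC/C(C)=C/C[C@H]1CC=C(C)[C@H](/C=C/C(C)=C/C[P+](c2ccccc2)(c2ccccc2)c2ccccc2)C1(C)C.[Br-]
F21 | step 24 | ylide of F20 | CC(=O)OC/C(C)=C/C[C@H]1CC=C(C)[C@H](/C=C/C(C)=C/C=P(c2ccccc2)(c2ccccc2)c2ccccc2)C1(C)C
F22 | step 24 | acetate of 33 | CC(C)=CC[C@H]1CC=C(C)[C@@H](/C=C/C(C)=C/C=C/C(C)=C/C=C/C=C(C)/C=C/C=C(C)/C=C/[C@H]2C(C)=CC[C@H](C/C=C(\C)COC(C)=O)C2(C)C)C1(C)C
A1 | alternative 1 | 5-(benzyloxymethyl)-4,4,6-trimethyl-6-vinyltetrahydro-2H-pyran-2-one (vinyl trans to benzyloxymethyl) | C=C[C@@]1(C)OC(=O)CC(C)(C)[C@@H]1COCc1ccccc1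
A2 | alternative 1 | cis-6-(benzyloxymethyl)-2,2,5-trimethylcyclohex-4-ene-1-carboxylic acid | OC(=O)[C@H]1CC=C(C)[C@@H](COCc2ccccc2)C1(C)C
A3 | alternative 2 | (R)-limonene | CC1=CC[C@@H](CC1)C(C)=C
A4 | alternative 2 | (3R,6E,8E)-6-methyl-10-oxo-3-(prop-1-en-2-yl)undeca-6,8-dien-1-yl acetate | CC(=O)OCC[C@@H](CC/C(C)=C/C=C/C(C)=O)C(C)=C
A5 | alternative 2 | cis-2-(2-acetoxyethyl)-α-ionone | CC(=O)OCC[C@H]1CC=C(C)[C@@H](/C=C/C(C)=O)C1(C)C
A6 | alternative 3 | benzyl 3,3-dimethyl-2-(prop-1-en-2-yl)-4-(prop-2-en-1-yl)hept-6-en-1-yl ether (single enantiomer at C2 of the chain) | C=CCC(CC=C)C(C)(C)[C@@H](COCc1ccccc1)C(C)=C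
A7 | alternative 3 | trans-2-allyl-α-cyclogeranyl benzyl ether | c1ccccc1COC[C@H]2C(C)=CC[C@H](CC=C)C2(C)C
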